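**Retrosynthetic overview**

1. Feature: O1, C2 with its catechol ring B, C3 and the fused benzene ring A form a 2-aryl-2,3-dihydrobenzofuran, which is a flavanone that has lost C4. C2 (S) can therefore be set on a chromanone, and the extruded C4 becomes a carboxyl handle on C3.
2. The six phenols come last (mesylate removal, then demethylation). The C3–aryl bond (ring D) comes from decarboxylative arylation of the C3 acid, trans to the C2 aryl group. The C5–styryl bond (ring E) comes from Heck coupling at C5–Br.
3. Key disconnection: the C3–C3a bond, by oxidative ring contraction of (2S)-6-bromo-3',4'-bis(mesyloxy)flavanone 5, with C4 leaving the ring as CO2Me.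
4. The flavanone comes from enantioselective conjugate addition of the mesylated catechol boronic acid to 6-bromochromone.
5. Ring order: the four benzene rings and the pyranone (as the chromone) are bought; the dihydrofuran ring is the only ring made, in step 4, by contraction.

Key step: step 4

Assumption: (R)-t-BuPyOx is taken to give the 2S flavanone, by analogy with the facial sense of this ligand class on cyclic enones; the sense is checked on compound 5 by CD against known (2S)-flavanones, and the antipodal ligand is used if it is the other way round.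

**Route**

Step 1
Reactants: 1 4-bromocatechol
Product: 2 4-bromo-1,2-phenylene bis(methanesulfonate)
Conditions: MsCl (2.5 equiv), Et3N (3 equiv), CH2Cl2, 0 °C → rt
Reagents that add atoms: methanesulfonyl chloride, CS(=O)(=O)Cl
Why: O-sulfonylation of both phenols (sulfene pathway with Et3N) is routine and leaves the catechol ring electron-poor and inert to oxidants.

Step 2
Reactants: 2 4-bromo-1,2-phenylene bis(methanesulfonate)
Product: 3 [3,4-bis(methylsulfonyloxy)phenyl]boronic acid
Conditions: second-generation XPhos aminobiphenyl palladacycle (XPhos)Pd(2'-amino-1,1'-biphenyl-2-yl)Cl (1 mol%), XPhos (2 mol%), B2(OH)4 (2 equiv), KOAc (3 equiv), EtOH, 80 °C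
Reagents that add atoms: tetrahydroxydiboron, OB(O)B(O)O
Why: Miyaura borylation with tetrahydroxydiboron gives the boronic acid directly, since oxidative addition of zerovalent palladium into C–Br is far faster than into the aryl C–OMs bonds under these conditions.

Step 3
Reactants: 3 [3,4-bis(methylsulfonyloxy)phenyl]boronic acid (2 equiv); 4 6-bromochromone
Product: 5 (2S)-6-bromo-2-[3,4-bis(methylsulfonyloxy)phenyl]chroman-4-one
Conditions: Pd(OCOCF3)2 (5 mol%), (R)-t-BuPyOx (6 mol%), NH4PF6 (30 mol%), H2O (5 equiv), ClCH2CH2Cl, 60 °C; recrystallisation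
Reagents that add atoms: none
Why: In this asymmetric conjugate addition of an arylboronic acid to a chromone (Hayashi–Miyaura type, run with a cationic divalent palladium–pyridinooxazoline catalyst), the aryl–palladium species inserts into the C2=C3 bond on the face selected by the ligand and sets C2 (S); the catalyst stays divalent, so C–Br and the mesylates are untouched, and the near-neutral medium does not open the flavanone.

Step 4
Reactants: 5 (2S)-6-bromo-2-[3,4-bis(methylsulfonyloxy)phenyl]chroman-4-one
Product: 7 methyl (2S,3S)-5-bromo-2-[3,4-bis(methylsulfonyloxy)phenyl]-2,3-dihydro-1-benzofuran-3-carboxylate (2,3-trans), via methyl enol ether (2S)-6-bromo-4-methoxy-2-[3,4-bis(methylsulfonyloxy)phenyl]-2H-chromene 6 (not isolated)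
Conditions: PhI(OAc)2 (1.3 equiv), conc. H2SO4 (1.5 equiv), HC(OMe)3, 0 °C → rt
Reagents that add atoms: trimethyl orthoformate, COC(OC)OC
Why: Acid and orthoformate convert the C4 ketone into enol ether 6, whose C3 is attacked by electrophilic trivalent iodine anti to the equatorial C2 aryl group while methanol closes C4 to a dimethyl ketal; the equatorial C3–I bond then lies antiperiplanar to the ring bond C4–C4a, so C4a migrates to C3 as iodobenzene leaves, and the dimethoxycarbenium ion at the extruded C4 collapses to the methyl ester on work-up. The closest known reaction type is the hypervalent-iodine (or thallium trinitrate) oxidative ring contraction of flavanones in trimethyl orthoformate, a member of the oxidative 1,2-aryl-shift family. The dihydrofuran ring is closed not by a cyclisation but by a 1,2-shift of an sp2 ring carbon through a bridged, phenonium-like transition state, which contracts the six-membered pyranone to the five-membered ring and forms the C3–C3a bond. The new C3 centre is controlled by the resident C2 centre: anti attack of iodine followed by inversion at C3 should place the ester trans to the C2 aryl group, which is also the thermodynamic arrangement, and C2 itself is untouched because the acidic, base-free medium gives no retro-oxa-Michael opening. The step needs migration of C4a in preference to the C2 aryl group (isoflavone pathway) and to loss of H-2 (flavone pathway); C4a is favoured because it is ortho to the donor O1 and antiperiplanar to iodine, and the two mesylates make ring B too electron-poor to bridge to C3.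

Step 5
Reactants: 7 methyl (2S,3S)-5-bromo-2-[3,4-bis(methylsulfonyloxy)phenyl]-2,3-dihydro-1-benzofuran-3-carboxylate; 8 3,5-dimethoxystyrene
Product: 9 methyl (2S,3S)-2-[3,4-bis(methylsulfonyloxy)phenyl]-5-[(E)-2-(3,5-dimethoxyphenyl)ethenyl]-2,3-dihydro-1-benzofuran-3-carboxylate
Conditions: Pd2(dba)3 (2 mol%), [HP(t-Bu)3]BF4 (8 mol%), Cy2NMe (1.2 equiv), 1,4-dioxane, 40 °C
Reagents that add atoms: none
Why: Mizoroki–Heck reaction at C5–Br (terminal arylation of the styrene, then syn β-hydride elimination) should give the E-stilbene; the bulky electron-rich phosphine allows near-ambient temperature with a hindered amine, so the β-aryloxy ester is not opened by E1cB, and any epimerisation at C3 is harmless because C3 is reset in step 9.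

Step 6
Reactants: 9 methyl (2S,3S)-2-[3,4-bis(methylsulfonyloxy)phenyl]-5-[(E)-2-(3,5-dimethoxyphenyl)ethenyl]-2,3-dihydro-1-benzofuran-3-carboxylate
Product: 10 (2S,3S)-2-[3,4-bis(methylsulfonyloxy)phenyl]-5-[(E)-2-(3,5-dimethoxyphenyl)ethenyl]-2,3-dihydro-1-benzofuran-3-carboxylic acid
Conditions: Me3SnOH (6 equiv), ClCH2CH2Cl, 75 °C; then 5% aq. HCl
Reagents that add atoms: trimethyltin hydroxide, C[Sn](C)(C)O
Why: Trimethyltin hydroxide ester hydrolysis proceeds through a tin carboxylate under essentially neutral conditions, so the methyl ester is cleaved without retro-oxa-Michael ring opening (the only event that could racemise C2) and without touching the sulfonates.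

Step 7
Reactants: 10 (2S,3S)-2-[3,4-bis(methylsulfonyloxy)phenyl]-5-[(E)-2-(3,5-dimethoxyphenyl)ethenyl]-2,3-dihydro-1-benzofuran-3-carboxylic acid
Product: 11 1,3-dioxoisoindolin-2-yl (2S,3S)-2-[3,4-bis(methylsulfonyloxy)phenyl]-5-[(E)-2-(3,5-dimethoxyphenyl)ethenyl]-2,3-dihydro-1-benzofuran-3-carboxylate
Conditions: N-hydroxyphthalimide (1.1 equiv), DIC (1.1 equiv), CH2Cl2, 0 °C → rt, no DMAP; filtration, used crude
Reagents that add atoms: N-hydroxyphthalimide, O=C1c2ccccc2C(=O)N1O
Why: Carbodiimide esterification of the acid with the acidic N-hydroxy imide gives the redox-active ester, and leaving out the amine catalyst avoids ketene formation or E1cB opening of the now more acidic C3–H.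

Step 8
Reactants: 12 1-bromo-3,5-dimethoxybenzene
Product: 14 (3,5-dimethoxyphenyl)zinc chloride (LiCl-complexed solution in THF), via (3,5-dimethoxyphenyl)magnesium bromide 13 (not isolated)
Conditions: Mg turnings, LiCl, THF, rt; then ZnCl2 (1.0 M in THF), 0 °C → rt; titration
Reagents that add atoms: zinc chloride, Cl[Zn]Cl
Why: LiCl-assisted Grignard formation followed by transmetalation to zinc gives the mild arylzinc nucleophile needed for the Negishi-type coupling.

Step 9
Reactants: 11 the redox-active ester of step 7; 14 (3,5-dimethoxyphenyl)zinc chloride (3 equiv)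
Product: 15 4-[(2S,3S)-3-(3,5-dimethoxyphenyl)-5-[(E)-2-(3,5-dimethoxyphenyl)ethenyl]-2,3-dihydro-1-benzofuran-2-yl]-1,2-phenylene bis(methanesulfonate)
Conditions: NiCl2(dme) (20 mol%), 4,4'-di-tert-butyl-2,2'-bipyridine (40 mol%), THF/DMF, rt
Reagents that add atoms: none
Why: In this nickel-catalysed decarboxylative Negishi-type arylation, single-electron transfer from low-valent nickel fragments the ester to CO2, phthalimide anion and a planar benzylic C3 radical, which the aryl–nickel species should capture on the face anti to the C2 aryl group, so that reductive elimination sets C3 (S) trans to the unchanged C2 centre; aryl mesylates and the stilbene are inert to the bipyridine–nickel catalyst at room temperature.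

Step 10
Reactants: 15 4-[(2S,3S)-3-(3,5-dimethoxyphenyl)-5-[(E)-2-(3,5-dimethoxyphenyl)ethenyl]-2,3-dihydro-1-benzofuran-2-yl]-1,2-phenylene bis(methanesulfonate)
Product: 16 4-[(2S,3S)-3-(3,5-dimethoxyphenyl)-5-[(E)-2-(3,5-dimethoxyphenyl)ethenyl]-2,3-dihydro-1-benzofuran-2-yl]benzene-1,2-diol
Conditions: LiN(i-Pr)2 (6 equiv), THF, −78 → 0 °C; then aq. NH4Cl, under argon
Reagents that add atoms: none
Why: In this base-induced cleavage of aryl methanesulfonates, the amide removes a proton from the S-methyl group (by far the most acidic C–H present) and the carbanion expels the phenoxide with loss of sulfene (E1cB), at a temperature at which H-3 is not removed and the new phenoxide cannot open the ring through a quinone methide.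

Step 11
Reactants: 16 4-[(2S,3S)-3-(3,5-dimethoxyphenyl)-5-[(E)-2-(3,5-dimethoxyphenyl)ethenyl]-2,3-dihydro-1-benzofuran-2-yl]benzene-1,2-diol
Product: 17 4-[(2S,3S)-3-(3,5-dihydroxyphenyl)-5-[(E)-2-(3,5-dihydroxyphenyl)ethenyl]-2,3-dihydro-1-benzofuran-2-yl]benzene-1,2-diol (CNP0207985.1)
Conditions: BBr3 (12 equiv, 1 M in CH2Cl2), CH2Cl2, −78 → 0 °C; then MeOH, H2O
Reagents that add atoms: none
Why: In this Lewis-acid ether cleavage (BBr3 demethylation), boron coordinates each methoxy oxygen and bromide removes the methyl group by SN2; the catechol is converted at once into its cyclic bromoborate, which keeps ring B electron-poor so that the C2–O1 bond should not ionise, and the low temperature spares the stilbene until aqueous methanol releases all six phenols.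

**Compound list**

1 | 4-bromocatechol | Oc1ccc(Br)cc1O | starting material
2 | 4-bromo-1,2-phenylene bis(methanesulfonate) | CS(=O)(=O)Oc1ccc(Br)cc1OS(C)(=O)=O | intermediate
3 | [3,4-bis(methylsulfonyloxy)phenyl]boronic acid | CS(=O)(=O)Oc1ccc(B(O)O)cc1OS(C)(=O)=O | intermediate
4 | 6-bromochromone (6-bromo-4H-chromen-4-one) | O=c1ccoc2ccc(Br)cc12 | starting material
5 | (2S)-6-bromo-2-[3,4-bis(methylsulfonyloxy)phenyl]chroman-4-one | O=C1C[C@@H](c2ccc(OS(C)(=O)=O)c(OS(C)(=O)=O)c2)Oc2ccc(Br)cc21 | intermediate
6 | (2S)-6-bromo-4-methoxy-2-[3,4-bis(methylsulfonyloxy)phenyl]-2H-chromene | COC1=C[C@@H](c2ccc(OS(C)(=O)=O)c(OS(C)(=O)=O)c2)Oc2ccc(Br)cc21 | intermediate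
7 | methyl (2S,3S)-5-bromo-2-[3,4-bis(methylsulfonyloxy)phenyl]-2,3-dihydro-1-benzofuran-3-carboxylate (trans) | Brc1ccc2c(c1)[C@H](C(=O)OC)[C@@H](c1ccc(OS(C)(=O)=O)c(OS(C)(=O)=O)c1)O2 | intermediate
8 | 3,5-dimethoxystyrene | C=Cc1cc(OC)cc(OC)c1 | starting material
9 | methyl (2S,3S)-2-[3,4-bis(methylsulfonyloxy)phenyl]-5-[(E)-2-(3,5-dimethoxyphenyl)ethenyl]-2,3-dihydro-1-benzofuran-3-carboxylate | COc1cc(OC)cc(/C=C/c2ccc3c(c2)[C@H](C(=O)OC)[C@@H](c2ccc(OS(C)(=O)=O)c(OS(C)(=O)=O)c2)O3)c1 | intermediate
10 | (2S,3S)-2-[3,4-bis(methylsulfonyloxy)phenyl]-5-[(E)-2-(3,5-dimethoxyphenyl)ethenyl]-2,3-dihydro-1-benzofuran-3-carboxylic acid | COc1cc(OC)cc(/C=C/c2ccc3c(c2)[C@H](C(=O)O)[C@@H](c2ccc(OS(C)(=O)=O)c(OS(C)(=O)=O)c2)O3)c1 | intermediate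
11 | 1,3-dioxoisoindolin-2-yl (2S,3S)-2-[3,4-bis(methylsulfonyloxy)phenyl]-5-[(E)-2-(3,5-dimethoxyphenyl)ethenyl]-2,3-dihydro-1-benzofuran-3-carboxylate | COc1cc(OC)cc(/C=C/c2ccc3c(c2)[C@H](C(=O)ON2C(=O)c4ccccc4C2=O)[C@@H](c2ccc(OS(C)(=O)=O)c(OS(C)(=O)=O)c2)O3)c1 | intermediate
12 | 1-bromo-3,5-dimethoxybenzene | COc1cc(Br)cc(OC)c1 | starting material
13 | (3,5-dimethoxyphenyl)magnesium bromide | COc1cc(OC)cc([Mg]Br)c1 | intermediate
14 | (3,5-dimethoxyphenyl)zinc chloride | COc1cc(OC)cc([Zn]Cl)c1 | intermediate
15 | 4-[(2S,3S)-3-(3,5-dimethoxyphenyl)-5-[(E)-2-(3,5-dimethoxyphenyl)ethenyl]-2,3-dihydro-1-benzofuran-2-yl]-1,2-phenylene bis(methanesulfonate) | COc1cc(OC)cc(/C=C/c2ccc3c(c2)[C@H](c2cc(OC)cc(OC)c2)[C@@H](c2ccc(OS(C)(=O)=O)c(OS(C)(=O)=O)c2)O3)c1 | intermediate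
16 | 4-[(2S,3S)-3-(3,5-dimethoxyphenyl)-5-[(E)-2-(3,5-dimethoxyphenyl)ethenyl]-2,3-dihydro-1-benzofuran-2-yl]benzene-1,2-diol | COc1cc(OC)cc(/C=C/c2ccc3c(c2)[C@H](c2cc(OC)cc(OC)c2)[C@@H](c2ccc(O)c(O)c2)O3)c1 | intermediate
17 | 4-[(2S,3S)-3-(3,5-dihydroxyphenyl)-5-[(E)-2-(3,5-dihydroxyphenyl)ethenyl]-2,3-dihydro-1-benzofuran-2-yl]benzene-1,2-diol | Oc1cc(O)cc(/C=C/c2ccc3c(c2)[C@H](c2cc(O)cc(O)c2)[C@@H](c2ccc(O)c(O)c2)O3)c1 | target

**Step count and risks**

Total step count: 11. Longest linear sequence: 10 steps (steps 1–7 and 9–11, from 4-bromocatechol); step 8 is a one-step side branch.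

Steps most likely to fail:

Step 4 (key step). The C3 iodane may lose H-2 instead of rearranging (dehydrogenation to the flavone), it may be displaced by methanol (3-methoxyflavanone), or migration may be slow because bromine sits meta to the migrating carbon. The fallback sets out from 5 and replaces the oxidative shift by a Wolff ring contraction. Detrifluoroacetylative diazo transfer (LiN(SiMe3)2, CF3CO2CH2CF3, THF, −78 °C) should give (2S)-6-bromo-2-[3,4-bis(methylsulfonyloxy)phenyl]-3-(trifluoroacetyl)chroman-4-one F1, and MsN3, Et3N and H2O in MeCN should turn it into (2R)-6-bromo-3-diazo-2-[3,4-bis(methylsulfonyloxy)phenyl]chroman-4-one F2 (the descriptor changes, the spatial arrangement at C2 does not). Irradiation at 365 nm in methanol should move C4a from C4 to the carbene carbon C3, and methanol should trap the ketene as the ester. Any cis isomer, methyl (2S,3R)-5-bromo-2-[3,4-bis(methylsulfonyloxy)phenyl]-2,3-dihydro-1-benzofuran-3-carboxylate F3, is epimerised with catalytic NaOMe in MeOH at 0 °C. The fallback comes back to the route at 7.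

Step 9. The benzylic C3 radical may dimerise or be reduced before nickel captures it, or face discrimination at the planar radical may be weak. The fallback sets out from 11 and forms the same bond by nickel-catalysed reductive cross-electrophile coupling with commercial 1-iodo-3,5-dimethoxybenzene (NiBr2(dme), 4,4'-di-tert-butyl-2,2'-bipyridine, Zn dust, DMA, rt). Here the aryl–nickel species arises by oxidative addition and no organozinc nucleophile is present. No new compound is made (F0), and the fallback comes back at 15.

Step 11. Once the catechol is free, the Lewis acid may ionise the C2–O1 bond (ring opening or epimerisation), or HBr released from the catechol may protonate the stilbene and start Friedel–Crafts oligomerisation. The fallback sets out from 15 and reverses the order of deprotection. BBr3 is applied while both mesylates still deactivate ring B and no O–H is present, which should give 4-[(2S,3S)-3-(3,5-dihydroxyphenyl)-5-[(E)-2-(3,5-dihydroxyphenyl)ethenyl]-2,3-dihydro-1-benzofuran-2-yl]-1,2-phenylene bis(methanesulfonate) F4. The sulfonates are then hydrolysed with degassed aqueous KOH in 1,4-dioxane at 40–50 °C under argon, for as short a time as possible, followed by aq. HCl. The fallback comes back at 17.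

**Further compounds**

F1 | step 4 | (2S)-6-bromo-2-[3,4-bis(methylsulfonyloxy)phenyl]-3-(trifluoroacetyl)chroman-4-one | O=C1C(C(=O)C(F)(F)F)[C@@H](c2ccc(OS(C)(=O)=O)c(OS(C)(=O)=O)c2)Oc2ccc(Br)cc21
F2 | step 4 | (2R)-6-bromo-3-diazo-2-[3,4-bis(methylsulfonyloxy)phenyl]chroman-4-one | O=C1C(=[N+]=[N-])[C@@H](c2ccc(OS(C)(=O)=O)c(OS(C)(=O)=O)c2)Oc2ccc(Br)cc21
F3 | step 4 | methyl (2S,3R)-5-bromo-2-[3,4-bis(methylsulfonyloxy)phenyl]-2,3-dihydro-1-benzofuran-3-carboxylate (cis) | Brc1ccc2c(c1)[C@@H](C(=O)OC)[C@@H](c1ccc(OS(C)(=O)=O)c(OS(C)(=O)=O)c1)O2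
F0 | step 9 | none | none
F4 | step 11 | 4-[(2S,3S)-3-(3,5-dihydroxyphenyl)-5-[(E)-2-(3,5-dihydroxyphenyl)ethenyl]-2,3-dihydro-1-benzofuran-2-yl]-1,2-phenylene bis(methanesulfonate) | Oc1cc(O)cc(/C=C/c2ccc3c(c2)[C@H](c2cc(O)cc(O)c2)[C@@H](c2ccc(OS(C)(=O)=O)c(OS(C)(=O)=O)c2)O3)c1
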